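Ochre runs longer than Monday's run on less incoming ligand, yet the two reach nearly the same dose θ. θ is the charge of incoming ligand times the time: 3.41 M·h at the end of ochre, 3.60 M·h at Monday's last reading.

common to all: starting complex 0.71 M

| charge | incoming ligand | remark | time |
|---|---|---|---|
| Wednesday's | 0.50 M | run made earlier |  |
| Monday's | 1.2 M | run made earlier |  |
| Sunday's | 2.1 M | run made earlier |  |
| ochre | 0.568 M |  | 6.0 h |
| teal | 2.84 M |  | 6.0 h |
| grey | 2.13 M |  | 6.0 h |

| run | time / h | complex with two exchanged / % |
|---|---|---|
| Wednesday's | 0.250 | 1.2 |
| Wednesday's | 0.417 | 0 |
| Wednesday's | 0.833 | 0 |
| Wednesday's | 1.50 | 0 |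
| Wednesday's | 3.00 | 1.3 |
| Monday's | 0.250 | 0 |
| Monday's | 0.833 | 0 |
| Monday's | 1.33 | 0 |
| Monday's | 2.00 | 3.4 |
| Monday's | 3.00 | 5.6 |
| Sunday's | 0.250 | 0 |
| Sunday's | 0.833 | 3.7 |
| Sunday's | 1.33 | 7.0 |
| Sunday's | 2.00 | 7.9 |
| Sunday's | 3.00 | 15.1 |

(standard deviation of a reading: 1 percentage point)



* which of these holds the largest part of the starting complex at the end of ochre (complex with two exchanged / complex with one exchanged / starting complex)
* which of these holds the largest part of the starting complex at the end of teal (complex with two exchanged / complex with one exchanged / starting complex)
* which of these holds the largest part of the starting complex at the end of grey (complex with two exchanged / complex with one exchanged / starting complex)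
* final complex with two exchanged in ochre, as a percentage of the starting complex charged

The flask is read here as two lags in series, starting complex to complex with one exchanged to complex with two exchanged. The rule assumes incoming ligand held at its charge, which makes each step pseudo-first-order and lets dose stand in for the clock, but ochre holds less incoming ligand than starting complex, so its estimate is rough. The zero of the scale is two equal lags, for which the early share of final product is 0.5 times the square of θ/D. D, the dose constant, is what a time constant is to a clock. Sunday's last reading gives D = 11.5 M·h. At Monday's dose this predicts 4.93 % against a reading of 5.6 %, with a scatter of 1 percentage point.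

For whoever takes over: ochre stays below D, so starting complex should still lead at the end, with about 4.42 % complex with two exchanged. Leave charge and clock alone. Grey and teal pass D, so the rule is not used for them.

The forecast, from “two successive bimolecular steps, each first order in ligand”, names starting complex for ochre, complex with two exchanged for teal and starting complex for grey, with 4.5 % in ochre.

    complex with one exchanged + incoming ligand ⇌ leaving ligand + complex with two exchanged (K = 15.0, k = 3.00 × 10⁻⁵ M⁻¹ s⁻¹)
    starting complex + incoming ligand ⇌ leaving ligand + complex with one exchanged (K = 0.300, k = 5.30 × 10⁻⁵ M⁻¹ s⁻¹)

The largest parts are starting complex in ochre, complex with two exchanged in teal and starting complex in grey, as forecast, and ochre ends at 4.36 % against the rule's 4.42 %. A neighbour of ochre charged with 0.97 M incoming ligand takes a dose of 5.82 M·h, for which D gives 12.9 %, and it stands at 10.6 %. The largest single effect on ochre's figure is the time given: left ten times as long, ochre stands at 22.7 % instead of 4.36 %. The shrinking supply of incoming ligand is a part of it: with the supply held, ochre stands at 7.13 %.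

(All runs were computed from invented constants.)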